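# Kaempferol 3-O-sulfate (14) by a chalcone-synthase-type Claisen cyclisation of a tetraketide

## The problem

Kaempferol 3-O-sulfate (14) is a flavonol: a benzo ring A with oxygen at C5, C7 and C8a is fused to a 4-pyranone ring C, which carries the 4-hydroxyphenyl ring B at C2 and the sulfated enol oxygen at C3. The molecule has no stereocentre, so the task is one of position and oxidation level, not of configuration. Four hydroxyls (O3, O5, O7, O4') must be told apart so that only O3 is sulfated, although the phenolic O7 and O4' are the first to react with sulfating agents. The aryl hydrogen sulfate is the fragile group: acid solvolyses it, its own acidity included. It therefore has to come late, and everything after it has to run close to neutral, which points to benzyl ethers and hydrogenolysis for the phenols. Ring C has to be closed and C3 raised to the enol oxidation level without letting the open-chain precursor close to a five-membered ring. The feature that opens the way is ring A itself. C4a carries the acyl carbon C4 between two oxygenated carbons, with the third oxygen para: the pattern of a 2-acylphloroglucinol, and thus of a cinnamoyl-capped 3,5,7-triketo ester folded by Claisen condensation (bond C4a–C5). Because this phloroglucinol is symmetric about the acyl group, either ortho oxygen can later become O1; what must be controlled is that the chain closes in the Claisen and not in the aldol sense.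

## Retrosynthesis

**14 from 12 (via 13).** The last cut removes the three benzyl ethers at O5, O7 and O4' and exchanges the counter-ion. Hydrogenolysis is the only common unmasking that is neutral; acetal or silyl groups would need acid or fluoride/base in the presence of the sulfate, and acyl groups would not survive the alkaline steps before it. The forward reaction must cleave three aryl benzyl ethers of the triethylammonium salt 12 without reducing the C2=C3 bond, and the salt 13 is converted into the free acid 14 only at the end.

**12 from 11.** The S–O3 bond is cut. The flavonol 11 has exactly one free hydroxyl, so sulfation needs no selectivity; a substrate with free O7 or O4' would be sulfated there first. The forward step is asked only to sulfate an acidic enol cleanly and to deliver a stable salt.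

**11 from 9 (via 10).** The O1–C2 bond and the C3–O bond are cut together, an Algar–Flynn–Oyamada disconnection to the 2'-hydroxychalcone 9. This closes ring C and installs O3 in one flask through the transient dihydroflavonol 10. The neighbouring choice, closing to a flavone first and oxidising C3 afterwards, costs a step and is kept as the reserve. The forward reaction must close the six-membered and not the five-membered ring.

**9 from 8.** Two O–benzyl bonds (para and one ortho oxygen of ring A) are cut. The benzyl groups are those needed at the end, and in 8 the last ortho hydroxyl is held in a hydrogen bond to the ketone. That hydroxyl is the one that must stay free to become O1, so substrate control gives the required pattern.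

**8 from 7 (key cut).** The C4a–C5 bond of ring A is cut, which unfolds the acylphloroglucinol 8 into the open-chain methyl 3,5,7-trioxo ester 7. The cut removes the only ring made so far and all three ring A oxygens trace back to chain carbonyls. Cutting the aryl–acyl bond instead (Friedel–Crafts acylation of a phloroglucinol by a cinnamoyl donor) suffers from conjugate addition of the electron-rich ring to the enone. An aldol-type cut of the chalcone would abandon the polyketide logic. The forward reaction must close C6 onto the ester carbon C1 in preference to C2 onto C7. The ring B oxygen is carried as its benzyl ether from the start, so 7 needs no extra protection or deprotection.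

**7 from 3 and 6.** The C6–C7 bond of the chain is cut, giving the diketo ester 3 as a terminal carbanion (its trianion) and the cinnamoyl donor 6. An N-methoxy-N-methylamide is preferred to an ester or acyl imidazolide because its tetrahedral adduct persists until work-up, so the acidic product cannot quench unreacted trianion. The forward reaction must add 1,2 and not 1,4 to the cinnamoyl unit.

**3 from 1; 6 from 4 (via 5).** Dehydroacetic acid 1 is a bulk chemical that already holds the six-carbon diketo acid chain; methanolysis through 2 with loss of the extra acetyl group gives 3. (E)-4-(Benzyloxy)cinnamic acid 4, the O-benzyl ether of p-coumaric acid, is a catalogue compound and is converted into 6 through its imidazolide 5.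

## Roads not taken

**Alternative 1:** The cut runs through C4–C4a and takes the C3 carbonyl oxygen from an external oxidant. The precursor is the racemic aryl propargyl ether A1. In the forward step Ph3PAuNTf2 (monovalent gold) and a quinoline N-oxide would turn the terminal alkyne into an α-oxo gold carbene, which attacks the ortho carbon of ring A and closes ring C as the racemic chroman-3-one A2.
- Merits: ring C and its C3 oxygen appear in one catalytic step, ring A is symmetric so both ortho positions are equivalent, and the electron-rich arene suits an electrophilic carbene. It avoids both the Claisen/aldol question and the five- versus six-membered ring question of the chosen plan, which is a real advantage.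
- Weak points: A1 is a secondary ether that is both propargylic and para-alkoxybenzylic, so it ionises easily under a Lewis-acidic metal. Its assembly competes with C-alkylation of the electron-rich phenol ring. A2 is still short of the target at C4: a benzylic oxidation of an enolisable, air-sensitive ketone is needed to reach the 3,4-dicarbonyl tautomer that is the flavonol. The C2 stereocentre formed is discarded.
- Comparison: the chosen plan sets against it bulk starting materials, no noble-metal step, and a ring A construction that delivers the full oxygen pattern at once. Step counts would be similar, but more of the steps of this alternative are without close analogy on so electron-rich a substrate.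

**Alternative 2:** Ring A is made last, on a finished ring C, by cutting C7–C8. The precursor is the pyranone β-keto ester A3. LiN(iPr)2 would deprotonate its 2-methyl group, and this vinylogous carbanion would attack the side-chain ester to close ring A as the 5,7-dihydroxychromone A4.
- Merits: O3 is set apart from all other oxygens from the beginning (as a methoxymethyl ether) and C3 never has to be oxidised. In this respect the alternative is better than the chosen plan, which needs an oxidative step to create O3.
- Weak points: A3 is a fully substituted 4-pyranone whose preparation is about as long as the target is complex. Its β-keto ester is deprotonated before the methyl group, so the ester must be attacked while it is part of an enolate. After the annulation O7 (and possibly O5) must be protected and the acetal removed by acid before sulfation, which adds protecting-group steps.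
- Comparison: the chosen plan sets against it the short access to 7 from two stock compounds. After the oxidation 9 → 11, O3 is the only free hydroxyl anyway, so the differentiation that A4 offers is matched without extra steps.

**Alternative 3:** The cut is C3–C4. The precursor is the ether-linked dialdehyde A5. A triazolium-derived N-heterocyclic carbene with base would turn the aromatic formyl group into an acyl-anion equivalent that adds to the aliphatic aldehyde, closing ring C as the racemic trans-dihydroflavonol A6. A6 is the same compound as the transient 10 of the chosen route.
- Merits: the tether fixes the ring size, so no five-membered closure can compete; the reaction is catalytic and metal-free; and A6 is one dehydrogenation from 11.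
- Weak points: A5 combines an α-aryloxy-α-aryl acetaldehyde, prone to enolisation and self-condensation, with a doubly ortho-alkoxylated benzaldehyde that is hindered and electron-rich. Which aldehyde becomes the acyl anion is therefore not secured, although both acyloin regioisomers would oxidise to the same flavonol. Making A5 needs an ether bond at a secondary benzylic carbon and two aldehyde unmaskings. The two stereocentres are erased in the next step.
- Comparison: both plans pass through the same dihydroflavonol. The alternative reaches it more securely with respect to ring size; the chosen plan reaches it in the same flask as the flavonol, from a chalcone that is five steps from bulk chemicals and has no sensitive aldehyde on the way.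

Key step: step 4

## Route

Remark on the chemistry (assumption): the target is taken as the free hydrogen sulfate as drawn. Because aryl hydrogen sulfates hydrolyse under their own acidity, the acid is released from its triethylammonium salt only in the last operation, by cold cation exchange and freeze-drying.

Step 1
Reactants: 1 dehydroacetic acid
Product: 3 methyl 3,5-dioxohexanoate, via methyl 2-acetyl-3,5-dioxohexanoate 2 (not isolated)
Conditions: Mg(OMe)2 (from Mg, MeOH), MeOH, reflux; then cold 1 M HCl
Reagents that add atoms: methanol, CO (delivered as Mg(OMe)2, CO[Mg]OC)
Why: Lactone methanolysis followed by retro-Claisen deacylation: methoxide opens the enol lactone of 1 to the triacylmethane 2, whose acetyl group is then cleaved off as methyl acetate; the diketo ester is held as a magnesium chelate, which should stop further cleavage.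

Step 2
Reactants: 4 (E)-4-(benzyloxy)cinnamic acid
Product: 6 (E)-3-[4-(benzyloxy)phenyl]-N-methoxy-N-methylprop-2-enamide, via acyl imidazolide 5 (not isolated)
Conditions: CDI, CH2Cl2, 25 °C; then MeNH(OMe)·HCl, 25 °C; aq. NaHCO3 wash
Reagents that add atoms: N,O-dimethylhydroxylamine hydrochloride, CNOC.Cl; 1,1'-carbonyldiimidazole, O=C(n1ccnc1)n1ccnc1 (its imidazolyl group stays only in 5)
Why: Amide formation through an acyl imidazolide: activation of the acid by CDI and aminolysis by the hydroxylamine are standard, and neither the E alkene nor the benzyl ether is touched.

Step 3
Reactants: 3 methyl 3,5-dioxohexanoate (1.3 equiv, as its trilithium trianion); 6 (E)-3-[4-(benzyloxy)phenyl]-N-methoxy-N-methylprop-2-enamide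
Product: 7 methyl (E)-9-[4-(benzyloxy)phenyl]-3,5,7-trioxonon-8-enoate
Conditions: 3, LiN(iPr)2 (3.2 equiv per 3), THF, −78 → 0 °C; then 6, −78 → 0 °C; cold aq. HCl to pH 4
Reagents that add atoms: none
Why: Polyanion acylation: three equivalents of amide base deprotonate 3 at C2, C4 and C6, and the last-formed, most basic terminal carbanion attacks the carbonyl of the N-methoxy-N-methylamide; the chelated tetrahedral adduct survives until work-up, so the more acidic product neither quenches the trianion nor is acylated again, and the hard carbanion together with the donor-deactivated β-carbon should favour 1,2- over 1,4-addition.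

Step 4
Reactants: 7 methyl (E)-9-[4-(benzyloxy)phenyl]-3,5,7-trioxonon-8-enoate
Product: 8 4-O-benzylnaringenin chalcone, (E)-3-[4-(benzyloxy)phenyl]-1-(2,4,6-trihydroxyphenyl)prop-2-en-1-one
Conditions: Mg(OMe)2 (5 equiv), MeOH, 25 → 60 °C; then ice-cold 1 M HCl, rapid extraction
Reagents that add atoms: none
Why: Mg(OMe)2 in methanol should deprotonate 7 at its two diketone methylenes, C4 and C6, to a magnesium-chelated bis-enolate, while the less acidic keto-ester methylene C2 stays largely protonated. The central carbon of the chelated 5,7-diketonate (C6) attacks the magnesium-coordinated ester carbonyl C1, methoxide leaves, and the resulting 2-acylcyclohexane-1,3,5-trione tautomerises at once to the aromatic acylphloroglucinol, which makes the closure irreversible. The closest known reaction type is the magnesium-alkoxide-mediated Claisen cyclisation of 3,5,7-triketo esters to 2-acylphloroglucinols, the laboratory counterpart of the chalcone synthase step. Ring A closes in the 6-exo-trig mode, the enolate carbon C6 adding to the exocyclic ester C=O with C1 to C6 as ring atoms. No stereocentre is formed, and the symmetry of the new ring makes its two ortho hydroxyls equivalent. The selectivity needed is Claisen closure (C6 onto C1) over aldol closure (C2 onto C7), over lactonisation through the C5 enol oxygen and over conjugate addition of C4 to C9. The substrate secures it because C7 sits inside a chelated enolate that is conjugated to the para-benzyloxystyryl donor and is therefore no longer electrophilic, because C2 is not the carbanion under this mild base, and because magnesium holds C6 and the ester in one chelated array. The methyl ester matches the methoxide base, so transesterification changes nothing.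

Step 5
Reactants: 8 4-O-benzylnaringenin chalcone
Product: 9 (E)-1-[2,4-bis(benzyloxy)-6-hydroxyphenyl]-3-[4-(benzyloxy)phenyl]prop-2-en-1-one
Conditions: BnBr (2.1 equiv), K2CO3, DMF, 0 → 25 °C
Reagents that add atoms: benzyl bromide, BrCc1ccccc1
Why: Williamson etherification under weak base: the para hydroxyl and one ortho hydroxyl are alkylated, whereas the last ortho hydroxyl is locked in the hydrogen bond to the ketone and stays free; material that had closed to the flavanone isomer during the work-up of step 4 is reopened by the carbonate and should converge on 9.

Step 6
Reactants: 9 (E)-1-[2,4-bis(benzyloxy)-6-hydroxyphenyl]-3-[4-(benzyloxy)phenyl]prop-2-en-1-one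
Product: 11 5,7-bis(benzyloxy)-2-[4-(benzyloxy)phenyl]-3-hydroxy-4H-chromen-4-one, via trans-dihydroflavonol 10 (not isolated)
Conditions: 30% aq. H2O2, 2 M aq. NaOH, MeOH/THF, 0 → 25 °C; then 1 M HCl
Reagents that add atoms: hydrogen peroxide, OO
Why: Algar–Flynn–Oyamada oxidation: the 2'-phenoxide closes onto the enone β-carbon while alkaline hydrogen peroxide oxidises the α-carbon, giving the trans-dihydroflavonol 10, which the same reagent dehydrogenates to the flavonol; the two stereocentres of 10 are transient and are erased, and the benzyl ethers are stable to the alkaline peroxide.

Step 7
Reactants: 11 5,7-bis(benzyloxy)-2-[4-(benzyloxy)phenyl]-3-hydroxy-4H-chromen-4-one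
Product: 12 triethylammonium 5,7-bis(benzyloxy)-2-[4-(benzyloxy)phenyl]-4-oxo-4H-chromen-3-yl sulfate
Conditions: SO3·NEt3 (5 equiv), NEt3, DMF, 40 °C
Reagents that add atoms: sulfur trioxide–triethylamine complex, CC[N+](CC)(CC)S(=O)(=O)[O-]
Why: O-Sulfation by an amine–sulfur trioxide complex: the 3-enol is the only free hydroxyl and is acidic enough to be sulfated readily, and the product is kept as its triethylammonium salt, the form in which aryl sulfates are stable.

Step 8
Reactants: 12 triethylammonium 5,7-bis(benzyloxy)-2-[4-(benzyloxy)phenyl]-4-oxo-4H-chromen-3-yl sulfate
Product: 14 kaempferol 3-O-sulfate, via triethylammonium kaempferol 3-O-sulfate 13 (not isolated)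
Conditions: H2 (1 atm), 10% Pd/C, THF/MeOH, 25 °C; filtration; then sulfonated polystyrene resin (H+ form), MeOH/H2O, 0 °C; freeze-drying
Reagents that add atoms: none
Why: Catalytic hydrogenolysis of the three aryl benzyl ethers under neutral conditions should leave the sulfate monoester salt and the tetrasubstituted, vinylogous-ester C2=C3 bond intact; brief cold passage through the acidic resin exchanges triethylammonium for a proton immediately before freeze-drying.

## Compound list

1 | dehydroacetic acid (3-acetyl-4-hydroxy-6-methyl-2H-pyran-2-one) | CC(=O)c1c(O)cc(C)oc1=O | starting material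
2 | methyl 2-acetyl-3,5-dioxohexanoate | COC(=O)C(C(C)=O)C(=O)CC(C)=O | intermediate (not isolated)
3 | methyl 3,5-dioxohexanoate | COC(=O)CC(=O)CC(C)=O | intermediate
4 | (E)-4-(benzyloxy)cinnamic acid | O=C(O)/C=C/c1ccc(OCc2ccccc2)cc1 | starting material
5 | (E)-3-[4-(benzyloxy)phenyl]-1-(1H-imidazol-1-yl)prop-2-en-1-one (acyl imidazolide) | O=C(/C=C/c1ccc(OCc2ccccc2)cc1)n1ccnc1 | intermediate (not isolated)
6 | (E)-3-[4-(benzyloxy)phenyl]-N-methoxy-N-methylprop-2-enamide | CON(C)C(=O)/C=C/c1ccc(OCc2ccccc2)cc1 | intermediate
7 | methyl (E)-9-[4-(benzyloxy)phenyl]-3,5,7-trioxonon-8-enoate | COC(=O)CC(=O)CC(=O)CC(=O)/C=C/c1ccc(OCc2ccccc2)cc1 | intermediate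
8 | 4-O-benzylnaringenin chalcone, (E)-3-[4-(benzyloxy)phenyl]-1-(2,4,6-trihydroxyphenyl)prop-2-en-1-one | O=C(/C=C/c1ccc(OCc2ccccc2)cc1)c1c(O)cc(O)cc1O | intermediate
9 | (E)-1-[2,4-bis(benzyloxy)-6-hydroxyphenyl]-3-[4-(benzyloxy)phenyl]prop-2-en-1-one | O=C(/C=C/c1ccc(OCc2ccccc2)cc1)c1c(O)cc(OCc2ccccc2)cc1OCc1ccccc1 | intermediate
10 | trans-5,7-bis(benzyloxy)-2-[4-(benzyloxy)phenyl]-3-hydroxychroman-4-one (racemic, drawn as the 2R,3R enantiomer) | O=C1c2c(OCc3ccccc3)cc(OCc3ccccc3)cc2O[C@H](c2ccc(OCc3ccccc3)cc2)[C@H]1O | intermediate (not isolated)
11 | 5,7-bis(benzyloxy)-2-[4-(benzyloxy)phenyl]-3-hydroxy-4H-chromen-4-one (5,7,4'-tri-O-benzylkaempferol) | O=c1c(O)c(-c2ccc(OCc3ccccc3)cc2)oc2cc(OCc3ccccc3)cc(OCc3ccccc3)c12 | intermediate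
12 | triethylammonium 5,7-bis(benzyloxy)-2-[4-(benzyloxy)phenyl]-4-oxo-4H-chromen-3-yl sulfate | CC[NH+](CC)CC.O=c1c(OS(=O)(=O)[O-])c(-c2ccc(OCc3ccccc3)cc2)oc2cc(OCc3ccccc3)cc(OCc3ccccc3)c12 | intermediate
13 | triethylammonium kaempferol 3-O-sulfate | CC[NH+](CC)CC.O=c1c(OS(=O)(=O)[O-])c(-c2ccc(O)cc2)oc2cc(O)cc(O)c12 | intermediate (not isolated)
14 | kaempferol 3-O-sulfate | O=c1c(OS(=O)(=O)O)c(-c2ccc(O)cc2)oc2cc(O)cc(O)c12 | target

## Step count and risks

Total step count: 8. Longest linear sequence: 7 steps (1 → 3 → 7 → 8 → 9 → 11 → 12 → 14; the branch from 4 through 6 is equally long).

**Step 4 (key step).** The most likely failure is closure of the chain in the wrong sense: aldol attack of C2 on C7 leading to resorcylate-type aromatisation, lactonisation through the C5 enol oxygen, or conjugate addition of C4 to C9. All come from the several nucleophilic and electrophilic sites in one flexible chain. The fallback sets out from 7 and returns at 8. Compound 7 is first lactonised on purpose by heating in toluene with loss of methanol to the pyranone 6-{(E)-4-[4-(benzyloxy)phenyl]-2-oxobut-3-en-1-yl}-4-hydroxy-2H-pyran-2-one F1. In F1 the former C2 and C4 are sp2 ring carbons that cannot reach C7 or C9, and the acyl acceptor has become an enol lactone. Mg(OMe)2 in methanol then effects the known pyranone-to-acylphloroglucinol rearrangement, in which the side-chain carbanion is C-acylated by the lactone carbonyl with ring opening, to give 8.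

**Step 3.** The most likely failure is conjugate addition of the trianion to the cinnamoyl β-carbon, or acylation before the third deprotonation is complete, which would place the acyl group at C4 or on oxygen. The fallback sets out from 6 and returns at 7, replacing acylation by aldol addition and oxidation. Reduction of 6 with iBu2AlH at −78 °C gives (E)-3-[4-(benzyloxy)phenyl]prop-2-enal F2. The trianion of 3 adds cleanly 1,2 to this aldehyde to give racemic methyl (E)-9-[4-(benzyloxy)phenyl]-7-hydroxy-3,5-dioxonon-8-enoate F3. Oxidation of the allylic alcohol with MnO2 (tetravalent manganese) in CH2Cl2 gives 7.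

**Step 6.** The most likely failure is closure of the five-membered instead of the six-membered ring (the aurone pathway). The benzyloxy group ortho to the ketone is known to favour it by twisting the carbonyl out of the ring plane; oxidative cleavage of the electron-rich ketone by peroxide is a lesser risk. The fallback sets out from 9 and returns at 11, separating ring closure from oxidation of C3. Catalytic I2 in DMSO at 120 °C cyclises and dehydrogenates 9 to the flavone 5,7-bis(benzyloxy)-2-[4-(benzyloxy)phenyl]-4H-chromen-4-one F4. Dimethyldioxirane in acetone/CH2Cl2 at 0 °C epoxidises the C2=C3 bond to racemic 5,7-bis(benzyloxy)-2-[4-(benzyloxy)phenyl]-2,3-epoxychroman-4-one F5. A catalytic amount of p-toluenesulfonic acid opens F5 to 11.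

**Step 8.** The most likely failure is loss of the sulfate by solvolysis if the medium turns acidic during hydrogenolysis or during the cation exchange; incomplete debenzylation or reduction of the C2=C3 bond is less likely. The fallback sets out from 11 and returns at 14, carrying the sulfate as a neutral diester until the end. Compound 11 is treated with 2,2,2-trichloroethyl chlorosulfate, NEt3 and 4-(dimethylamino)pyridine in THF to give 5,7-bis(benzyloxy)-2-[4-(benzyloxy)phenyl]-4-oxo-4H-chromen-3-yl 2,2,2-trichloroethyl sulfate F6, which can be purified on silica. Pd/C with HCO2NH4 in MeOH then removes the benzyl ethers and the trichloroethyl group together under buffered conditions to give ammonium kaempferol 3-O-sulfate F7. The same cold cation exchange gives 14.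

## Further compounds

F1 | step 4 | 6-{(E)-4-[4-(benzyloxy)phenyl]-2-oxobut-3-en-1-yl}-4-hydroxy-2H-pyran-2-one | O=C(Cc1cc(O)cc(=O)o1)/C=C/c1ccc(OCc2ccccc2)cc1
F2 | step 3 | (E)-3-[4-(benzyloxy)phenyl]prop-2-enal | O=C/C=C/c1ccc(OCc2ccccc2)cc1
F3 | step 3 | methyl (E)-9-[4-(benzyloxy)phenyl]-7-hydroxy-3,5-dioxonon-8-enoate (racemic) | COC(=O)CC(=O)CC(=O)CC(O)/C=C/c1ccc(OCc2ccccc2)cc1
F4 | step 6 | 5,7-bis(benzyloxy)-2-[4-(benzyloxy)phenyl]-4H-chromen-4-one | O=c1cc(-c2ccc(OCc3ccccc3)cc2)oc2cc(OCc3ccccc3)cc(OCc3ccccc3)c12
F5 | step 6 | 5,7-bis(benzyloxy)-2-[4-(benzyloxy)phenyl]-2,3-epoxychroman-4-one (racemic; the cis ring fusion is the only one possible) | O=C1c2c(OCc3ccccc3)cc(OCc3ccccc3)cc2OC2(c3ccc(OCc4ccccc4)cc3)OC12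
F6 | step 8 | 5,7-bis(benzyloxy)-2-[4-(benzyloxy)phenyl]-4-oxo-4H-chromen-3-yl 2,2,2-trichloroethyl sulfate | O=c1c(OS(=O)(=O)OCC(Cl)(Cl)Cl)c(-c2ccc(OCc3ccccc3)cc2)oc2cc(OCc3ccccc3)cc(OCc3ccccc3)c12
F7 | step 8 | ammonium kaempferol 3-O-sulfate | [NH4+].O=c1c(OS(=O)(=O)[O-])c(-c2ccc(O)cc2)oc2cc(O)cc(O)c12
A1 | alternative 1 | 1,3-bis(benzyloxy)-5-({1-[4-(benzyloxy)phenyl]prop-2-yn-1-yl}oxy)benzene (racemic) | C#CC(Oc1cc(OCc2ccccc2)cc(OCc2ccccc2)c1)c1ccc(OCc2ccccc2)cc1
A2 | alternative 1 | 5,7-bis(benzyloxy)-2-[4-(benzyloxy)phenyl]chroman-3-one (racemic) | O=C1Cc2c(OCc3ccccc3)cc(OCc3ccccc3)cc2OC1c1ccc(OCc2ccccc2)cc1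
A3 | alternative 2 | methyl 3-{6-[4-(benzyloxy)phenyl]-5-(methoxymethoxy)-2-methyl-4-oxo-4H-pyran-3-yl}-3-oxopropanoate | COC(=O)CC(=O)c1c(C)oc(-c2ccc(OCc3ccccc3)cc2)c(OCOC)c1=O
A4 | alternative 2 | 4'-O-benzyl-3-O-(methoxymethyl)kaempferol | COCOc1c(-c2ccc(OCc3ccccc3)cc2)oc2cc(O)cc(O)c2c1=O
A5 | alternative 3 | 2-[3,5-bis(benzyloxy)-2-formylphenoxy]-2-[4-(benzyloxy)phenyl]acetaldehyde (racemic) | O=CC(Oc1cc(OCc2ccccc2)cc(OCc2ccccc2)c1C=O)c1ccc(OCc2ccccc2)cc1
A6 | alternative 3 | trans-5,7,4'-tri-O-benzyldihydrokaempferol (racemic, drawn as the 2R,3R enantiomer; identical with 10) | O=C1c2c(OCc3ccccc3)cc(OCc3ccccc3)cc2O[C@H](c2ccc(OCc3ccccc3)cc2)[C@H]1O
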